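**Retrosynthetic overview**
1. (2S,3S)-trans-δ-viniferin ⇐ fivefold O-demethylation, with acid-mediated epimerization at C2, of the 2,3-cis penta-O-methyl ether.
2. cis-Penta-O-methyl ether ⇐ one telescoped operation that makes the C5–CH= bond (Mizoroki–Heck coupling with 3,5-dimethoxystyrene) and the C2–C3 bond of the dihydrofuran ring (enantioselective Rh-carbene 1,5 C–H insertion) from an acyclic, achiral diaryl ketone hydrazone.
3. Enabling feature: C5 of the benzo ring (C3a–C7a) is para to O1 and remote from C2/C3, so a bromine there is ignored by the rhodium carbene and is afterwards the only site for palladium. C2–H is a benzylic, O1-activated C–H bond 1,5 to C3. The O1–C2 bond, benzylic to a para-oxygenated aryl ring, can be ionized at the end to turn cis into trans.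
4. Hydrazone ⇐ diaryl ketone ⇐ aryl Grignard addition and oxidation ⇐ O-benzylation of 5-bromosalicylaldehyde.
5. Ring order: the three benzene rings are bought in; the only ring made is the dihydrofuran ring (O1–C2–C3–C3a–C7a), closed in the key step.

Key step: step 5

Assumption: Rh2(S-PTAD)4 is taken as the catalyst enantiomer that leads to the 3S series; if the sense of induction is the opposite, Rh2(R-PTAD)4 is used with no other change.

**Route**

Step 1
Reactants: 1 5-bromo-2-hydroxybenzaldehyde; 2 4-methoxybenzyl chloride
Product: 3 5-bromo-2-[(4-methoxyphenyl)methoxy]benzaldehyde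
Conditions: K2CO3, KI (cat.), DMF, 60 °C
Reagents that add atoms: none
Why: Williamson ether synthesis: the phenoxide of 1 displaces chloride from the benzylic halide by SN2 and installs the O–CH2–aryl unit whose CH2 later becomes C2.

Step 2
Reactants: 3 5-bromo-2-[(4-methoxyphenyl)methoxy]benzaldehyde; 4 3,5-dimethoxyphenylmagnesium chloride (THF solution)
Product: 5 rac-{5-bromo-2-[(4-methoxyphenyl)methoxy]phenyl}(3,5-dimethoxyphenyl)methanol
Conditions: THF, 0 °C to rt; aq. NH4Cl
Reagents that add atoms: none
Why: Grignard addition to the aldehyde should give the diaryl carbinol; its stereocenter is removed by oxidation in the next step, and the aryl bromide should not exchange with an aryl Grignard reagent at this temperature.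

Step 3
Reactants: 5 rac-{5-bromo-2-[(4-methoxyphenyl)methoxy]phenyl}(3,5-dimethoxyphenyl)methanol
Product: 6 {5-bromo-2-[(4-methoxyphenyl)methoxy]phenyl}(3,5-dimethoxyphenyl)methanone
Conditions: Dess–Martin periodinane (DMP), NaHCO3, CH2Cl2, rt
Reagents that add atoms: none
Why: Dess–Martin oxidation of a secondary benzylic alcohol to the diaryl ketone runs under buffered neutral conditions that leave the benzylic ether and the aryl bromide untouched.

Step 4
Reactants: 6 {5-bromo-2-[(4-methoxyphenyl)methoxy]phenyl}(3,5-dimethoxyphenyl)methanone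
Product: 7 hydrazone of ketone 6 (E/Z mixture)
Conditions: N2H4·H2O (excess), AcOH (cat.), EtOH, 80 °C, under argon
Reagents that add atoms: hydrazine (as hydrate), NN
Why: Acid-catalysed hydrazone formation with excess hydrazine should give the N-unsubstituted hydrazone, and both C=N isomers lead to the same diazo compound.

Step 5
Reactants: 7 hydrazone of ketone 6; 8 3,5-dimethoxystyrene
Product: 11 (2R,3S)-3-(3,5-dimethoxyphenyl)-5-[(E)-2-(3,5-dimethoxyphenyl)ethenyl]-2-(4-methoxyphenyl)-2,3-dihydro-1-benzofuran (2,3-cis), via diaryldiazomethane 9 (not isolated), via cis-bromide 10 (not isolated)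
Conditions: (a) activated MnO2, CH2Cl2, 0 °C, filtration through Celite; (b) Rh2(S-PTAD)4 (1 mol %), CH2Cl2, 0 °C to rt; (c) solvent exchange to DMF without work-up, then 8, Pd(OAc)2, P(o-tol)3, K2CO3, 100 °C
Reagents that add atoms: none
Why: MnO2 dehydrogenates hydrazone 7 to diaryldiazomethane 9, which Rh2(S-PTAD)4 turns into a donor/donor carbene that inserts into the ether-activated benzylic C–H bond of the O–CH2–aryl group; the closest known reaction type is the enantioselective intramolecular C–H insertion of donor/donor rhodium carbenes that gives cis-2,3-diaryl-2,3-dihydrobenzofurans. The dihydrofuran ring closes by 1,5-insertion through a five-membered transition state (new C2–C3 bond); C3 is set by the chiral carboxylate ligands of the catalyst, and C2 follows as cis because the concerted insertion places both aryl groups on the same face. The C5–Br bond is inert to the rhodium carbene and becomes the only site for oxidative addition once palladium is added; syn-carbopalladation of styrene 8 at its terminal carbon and syn-β-hydride elimination then form the C5–CH= bond and the E alkene (Mizoroki–Heck reaction). The step needs chemoselectivity in the carbene stage (insertion instead of azine formation or cyclopropanation) and site selectivity in the coupling; the first is secured by the 1,5-relationship between the carbene carbon and the O–CH2 group and by adding the styrene only after nitrogen evolution has ended, the second by the single C–Br bond para to O1. The cis relationship at C2 is corrected in step 6, so only the configuration at C3 has to be right here.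

Step 6
Reactants: 11 (2R,3S)-cis-penta-O-methyl ether
Product: 12 (2S,3S)-trans-delta-viniferin
Conditions: BBr3 (excess), CH2Cl2, −78 °C to rt; MeOH quench and stirring at rt; aq. NaHCO3
Reagents that add atoms: none
Why: Lewis-acid ether cleavage with BBr3 should free all five phenols, while reversible acid ionization of the O1–C2 bond (benzylic cation stabilized by the para-oxygenated aryl ring) and re-closure deliver the thermodynamically favoured trans isomer with C3 untouched, that is (2S,3S).

**Compound list**
1 | 5-bromo-2-hydroxybenzaldehyde (5-bromosalicylaldehyde) | O=Cc1cc(Br)ccc1O | starting material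
2 | 4-methoxybenzyl chloride | COc1ccc(CCl)cc1 | starting material
3 | 5-bromo-2-[(4-methoxyphenyl)methoxy]benzaldehyde | COc1ccc(COc2ccc(Br)cc2C=O)cc1 | intermediate
4 | 3,5-dimethoxyphenylmagnesium chloride | COc1cc(OC)cc([Mg]Cl)c1 | starting material
5 | rac-{5-bromo-2-[(4-methoxyphenyl)methoxy]phenyl}(3,5-dimethoxyphenyl)methanol | COc1ccc(COc2ccc(Br)cc2C(O)c2cc(OC)cc(OC)c2)cc1 | intermediate
6 | {5-bromo-2-[(4-methoxyphenyl)methoxy]phenyl}(3,5-dimethoxyphenyl)methanone | COc1ccc(COc2ccc(Br)cc2C(=O)c2cc(OC)cc(OC)c2)cc1 | intermediate
7 | hydrazone of ketone 6 (E/Z mixture) | COc1ccc(COc2ccc(Br)cc2C(=NN)c2cc(OC)cc(OC)c2)cc1 | intermediate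
8 | 3,5-dimethoxystyrene (1-ethenyl-3,5-dimethoxybenzene) | C=Cc1cc(OC)cc(OC)c1 | starting material
9 | 4-bromo-2-[diazo(3,5-dimethoxyphenyl)methyl]-1-[(4-methoxyphenyl)methoxy]benzene | COc1ccc(COc2ccc(Br)cc2C(=[N+]=[N-])c2cc(OC)cc(OC)c2)cc1 | intermediate
10 | (2R,3S)-5-bromo-3-(3,5-dimethoxyphenyl)-2-(4-methoxyphenyl)-2,3-dihydro-1-benzofuran (2,3-cis) | COc1ccc([C@@H]2Oc3ccc(Br)cc3[C@@H]2c2cc(OC)cc(OC)c2)cc1 | intermediate
11 | (2R,3S)-3-(3,5-dimethoxyphenyl)-5-[(E)-2-(3,5-dimethoxyphenyl)ethenyl]-2-(4-methoxyphenyl)-2,3-dihydro-1-benzofuran (2,3-cis) | COc1ccc([C@@H]2Oc3ccc(/C=C/c4cc(OC)cc(OC)c4)cc3[C@@H]2c2cc(OC)cc(OC)c2)cc1 | intermediate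
12 | (2S,3S)-trans-delta-viniferin | Oc1ccc([C@H]2Oc3ccc(/C=C/c4cc(O)cc(O)c4)cc3[C@@H]2c2cc(O)cc(O)c2)cc1 | target

**Step count and risks**

Total step count: 6. Longest linear sequence: 6 steps (from 1).

Steps most likely to fail:

1. Step 5. The palladium catalyst may be inhibited by rhodium, azine or manganese residues carried through the telescoped sequence, so that the coupling stalls, and the insertion may lose enantio- or diastereoselectivity when it cannot be optimized on its own. The fallback changes the order of bond formation and sets out from ketone 6. Mizoroki–Heck coupling of 6 with 8 (Pd(OAc)2, P(o-tol)3, K2CO3, DMF, 100 °C) should give the stilbene ketone F1. Condensation with hydrazine hydrate should give the hydrazone F2. MnO2 should then give the diazo compound F3, which is not isolated, and Rh2(S-PTAD)4 should close the dihydrofuran ring by the same 1,5 C–H insertion. The sequence comes back to the route at 11.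

2. Step 6. Fivefold Lewis-acid demethylation in the presence of the electron-rich stilbene may cause acid-induced oligomerization or cyclization of the alkene, or incomplete re-closure of the dihydrofuran ring. The fallback frees the phenols before the alkene exists. The sequence of step 5 is stopped after the rhodium stage and 10 is isolated. BBr3 (CH2Cl2, −78 °C to rt) should give, with the same epimerization at C2, the trans bromo triphenol F4. Ac2O and pyridine should give the triacetate F5. Mizoroki–Heck coupling with commercial 3,5-diacetoxystyrene (CC(=O)Oc1cc(C=C)cc(OC(C)=O)c1; Pd(OAc)2, P(o-tol)3, NaOAc, DMF, 100 °C) should give the pentaacetate F6. K2CO3 in MeOH at 0 °C to rt should remove the five acetates. The sequence sets out from 10 and comes back to the route at 12.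

3. Step 4. Condensation at the hindered, electron-rich ortho-alkoxy diaryl ketone may stay incomplete, or the hydrazone may go on to the azine. The fallback uses a different diazo precursor and sets out from ketone 6. Tosylhydrazide (cat. HCl, EtOH, 70 °C) should give the N-tosylhydrazone F7. Its sodium salt (NaH, dioxane) should release the diazo compound thermally (Bamford–Stevens reaction) in the presence of Rh2(S-PTAD)4; this comes back to the route at 9 within step 5, which then continues unchanged.

Further compounds
F1 | step 5 | {5-[(E)-2-(3,5-dimethoxyphenyl)ethenyl]-2-[(4-methoxyphenyl)methoxy]phenyl}(3,5-dimethoxyphenyl)methanone | COc1ccc(COc2ccc(/C=C/c3cc(OC)cc(OC)c3)cc2C(=O)c2cc(OC)cc(OC)c2)cc1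
F2 | step 5 | hydrazone of ketone F1 (E/Z mixture) | COc1ccc(COc2ccc(/C=C/c3cc(OC)cc(OC)c3)cc2C(=NN)c2cc(OC)cc(OC)c2)cc1
F3 | step 5 | diazo compound from hydrazone F2 | COc1ccc(COc2ccc(/C=C/c3cc(OC)cc(OC)c3)cc2C(=[N+]=[N-])c2cc(OC)cc(OC)c2)cc1
F4 | step 6 | (2S,3S)-5-bromo-3-(3,5-dihydroxyphenyl)-2-(4-hydroxyphenyl)-2,3-dihydro-1-benzofuran (2,3-trans) | Oc1ccc([C@H]2Oc3ccc(Br)cc3[C@@H]2c2cc(O)cc(O)c2)cc1
F5 | step 6 | tri-O-acetate of F4 | CC(=O)Oc1ccc([C@H]2Oc3ccc(Br)cc3[C@@H]2c2cc(OC(C)=O)cc(OC(C)=O)c2)cc1
F6 | step 6 | penta-O-acetyl-(2S,3S)-trans-delta-viniferin | CC(=O)Oc1ccc([C@H]2Oc3ccc(/C=C/c4cc(OC(C)=O)cc(OC(C)=O)c4)cc3[C@@H]2c2cc(OC(C)=O)cc(OC(C)=O)c2)cc1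
F7 | step 4 | N-tosylhydrazone of ketone 6 | COc1ccc(COc2ccc(Br)cc2C(=NNS(=O)(=O)c2ccc(C)cc2)c2cc(OC)cc(OC)c2)cc1
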